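## Retrosynthetic overview

- **Feature used:** the oxygen of the CH2OH on the alkene carbon and the oxygen of the CH(OH) next to the butenolide are linked by a five-carbon path (CH2–C=CH–CH2–CH) and lie cis across the trisubstituted C=C. One silicon atom between the two oxygens makes this Z alkene the cis double bond of an eight-membered 1,3-dioxa-2-silacyclooct-5-ene ring.
- **Disconnections, last to first:** the two Si–O bonds (fluoride); the ring C=C by ring-closing metathesis between a 2-methylidene alkyl ether and a homoallyl ether on one Si(iPr)2; the two Si–O bonds joining fragment A (C19 primary allylic alcohol) and fragment B (R butenolide carbinol).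
- **Fragment A:** dihydro-β-ionone → terminal alkyne → methylalumination/oxirane (E alkene fixed by syn addition) → bromide → Grignard addition to propargyl alcohol under CuI.
- **Fragment B:** furan-3-carbaldehyde → asymmetric allylboration (R carbinol) → singlet-oxygen oxidation and borohydride reduction (the furan ring becomes the butenolide ring).
- **Ring order:** the cyclohexene ring is bought; the butenolide ring is made on fragment B before coupling; the eight-membered silicon ring is closed in the key step and opened in the last step.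

Key step: step 9

Remark: (+)-B-allyldiisopinocampheylborane (the reagent derived from (−)-α-pinene) is assumed to be used as its commercial solution. Its face selectivity is assigned by analogy with benzaldehyde, which it converts into the R homoallylic alcohol.

## Route

Step 1
Reactants: 1 dihydro-β-ionone [4-(2,6,6-trimethylcyclohex-1-en-1-yl)butan-2-one]
Product: 4 2-(but-3-yn-1-yl)-1,3,3-trimethylcyclohex-1-ene, via enol diethyl phosphate 2 (not isolated), via lithium acetylide 3 (not isolated)
Conditions: LiN(iPr)2 (1.05 equiv), THF, −78 °C; ClP(O)(OEt)2, −78 °C to rt; then LiN(iPr)2 (2.3 equiv), THF, −78 °C to rt; H2O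
Reagents that add atoms: none
Why: Kinetic deprotonation by the hindered amide at −78 °C takes a methyl proton of the methyl ketone, O-phosphorylation gives 2, and base-induced 1,2-elimination of diethyl phosphate gives the terminal alkyne, held as acetylide 3 until the water quench (enol phosphate route from a methyl ketone to a terminal alkyne); the tetrasubstituted ring alkene is inert.

Step 2
Reactants: 4 2-(but-3-yn-1-yl)-1,3,3-trimethylcyclohex-1-ene
Product: 7 (3E)-4-methyl-6-(2,6,6-trimethylcyclohex-1-en-1-yl)hex-3-en-1-ol, via alkenyldimethylalane 5 (not isolated), via lithium butylalanate 6 (not isolated)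
Conditions: Me3Al (2 equiv), Cp2ZrCl2 (0.25 equiv), ClCH2CH2Cl, rt; volatiles removed; n-BuLi (1 equiv), hexane–THF, 0 °C; oxirane, 0 °C to rt; 3 M HCl
Reagents that add atoms: trimethylaluminium, C[Al](C)C; oxirane, C1CO1
Why: Zirconium-catalysed methylalumination (Negishi carboalumination) adds CH3 and Al syn across the terminal alkyne with Al on the terminal carbon, so the chain and the new C–C bond end up trans (E), and the butyl ate complex 6 opens oxirane at carbon with retention of the alkene geometry.

Step 3
Reactants: 7 (3E)-4-methyl-6-(2,6,6-trimethylcyclohex-1-en-1-yl)hex-3-en-1-ol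
Product: 8 2-[(3E)-6-bromo-3-methylhex-3-en-1-yl]-1,3,3-trimethylcyclohex-1-ene
Conditions: CBr4, PPh3, CH2Cl2, 0 °C
Reagents that add atoms: carbon tetrabromide, BrC(Br)(Br)Br
Why: Appel reaction, in which the alkoxyphosphonium ion formed from PPh3 and CBr4 is displaced by bromide at the primary carbon under neutral conditions that leave both alkenes untouched.

Step 4
Reactants: 8 2-[(3E)-6-bromo-3-methylhex-3-en-1-yl]-1,3,3-trimethylcyclohex-1-ene; 9 prop-2-yn-1-ol (propargyl alcohol)
Product: 13 (5E)-6-methyl-2-methylidene-8-(2,6,6-trimethylcyclohex-1-en-1-yl)oct-5-en-1-ol, via Grignard reagent 10 (not isolated), via bromomagnesium propargyl alkoxide 11 (not isolated), via alkenylmagnesium alkoxide 12 (not isolated)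
Conditions: 8, Mg turnings, Et2O, reflux; separately 9 (1.2 equiv), EtMgBr (1.2 equiv), Et2O, 0 °C; the two solutions combined, CuI (10 mol%), 0 °C to rt; cold 1 M HCl
Reagents that add atoms: none
Why: Copper-catalysed carbomagnesiation of a propargylic alkoxide, in which the alkoxide directs anti addition of the primary alkyl group to the internal alkyne carbon and of magnesium to the terminal carbon (12), and protonation gives the 2-substituted prop-2-en-1-ol; ethylmagnesium bromide is spent on the hydroxyl proton so that 10 is not lost as hydrocarbon.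

Step 5
Reactants: 14 furan-3-carbaldehyde
Product: 16 (1R)-1-(furan-3-yl)but-3-en-1-ol, via diisopinocampheylborinate 15 (not isolated)
Conditions: (+)-Ipc2B(allyl) (1.2 equiv), Et2O–pentane, −100 to −78 °C; then 3 M NaOH, 30% H2O2, 0 °C to rt
Reagents that add atoms: (+)-B-allyldiisopinocampheylborane, C=CCB([C@H]1C[C@H]2C[C@H](C2(C)C)[C@@H]1C)[C@H]1C[C@H]2C[C@H](C2(C)C)[C@@H]1C
Why: Brown asymmetric allylboration through a chair six-membered transition state in which the isopinocampheyl groups derived from (−)-α-pinene direct the allyl group to the Re face of the aryl aldehyde, which sets the R carbinol centre before oxidative cleavage of borinate 15.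

Step 6
Reactants: 16 (1R)-1-(furan-3-yl)but-3-en-1-ol
Product: 18 5-hydroxy-4-[(1R)-1-hydroxybut-3-en-1-yl]furan-2(5H)-one (both C5 epimers), via furan endoperoxide 17 (not isolated)
Conditions: O2, visible light, tetraphenylporphyrin (cat.), iPr2NEt, CH2Cl2, −78 °C
Reagents that add atoms: dioxygen, O=O
Why: Singlet oxygen adds [4+2] across C2 and C5 of the furan to give 17, and the hindered amine removes the less hindered bridgehead proton remote from the side chain (Kornblum–DeLaMare-type fragmentation), which places the lactone carbonyl away from the substituent and gives the 4-substituted 5-hydroxybutenolide; the monosubstituted alkene does not react with singlet oxygen at −78 °C and the carbinol centre is untouched.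

Step 7
Reactants: 18 5-hydroxy-4-[(1R)-1-hydroxybut-3-en-1-yl]furan-2(5H)-one
Product: 20 4-[(1R)-1-hydroxybut-3-en-1-yl]furan-2(5H)-one, via hydroxy carboxylate 19 (not isolated)
Conditions: NaBH4, EtOH, 0 °C; then 1 M HCl to pH 2, rt
Reagents that add atoms: none
Why: The hydroxybutenolide reacts through its ring-opened formyl carboxylate, borohydride reduces the aldehyde to the primary alcohol of 19, and acidification closes the five-membered lactone onto that cis CH2OH (reduction–lactonisation of a γ-hydroxybutenolide), while the secondary carbinol, trans to the carboxyl group across the alkene, cannot lactonise and keeps its R configuration.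

Step 8
Reactants: 20 4-[(1R)-1-hydroxybut-3-en-1-yl]furan-2(5H)-one; 21 dichlorodi(propan-2-yl)silane; 13 (5E)-6-methyl-2-methylidene-8-(2,6,6-trimethylcyclohex-1-en-1-yl)oct-5-en-1-ol
Product: 23 4-[(1R)-1-({[(5E)-6-methyl-2-methylidene-8-(2,6,6-trimethylcyclohex-1-en-1-yl)oct-5-en-1-yl]oxy}di(propan-2-yl)silyl)oxybut-3-en-1-yl]furan-2(5H)-one (diisopropylsilylene bis-ether of 13 and 20), via chlorosilyl ether 22 (not isolated)
Conditions: 20, 21 (1.0 equiv), imidazole, CH2Cl2, 0 °C to rt; then 13, imidazole, DMAP (cat.), rt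
Reagents that add atoms: none
Why: Stepwise nucleophilic substitution at silicon, in which the hindered secondary alcohol takes one chloride of the bulky dichlorosilane and stops at monochloride 22, after which the unhindered primary allylic alcohol 13 displaces the second chloride to give the unsymmetrical bis-alkoxysilane without touching the stereocentre.

Step 9
Reactants: 23 diisopropylsilylene bis-ether of 13 and 20
Product: 24 4-[(5Z,8R)-5-[(3E)-4-methyl-6-(2,6,6-trimethylcyclohex-1-en-1-yl)hex-3-en-1-yl]-2,2-di(propan-2-yl)-1,3-dioxa-2-silacyclooct-5-en-8-yl]furan-2(5H)-one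
Conditions: second-generation Grubbs catalyst RuCl2(PCy3)(H2IMes)(=CHPh) (10 mol%), degassed toluene (2 mM), 80 °C, argon sparge
Reagents that add atoms: none
Why: The ruthenium benzylidene exchanges onto the monosubstituted vinyl group of 23, the only unhindered alkene, and the resulting alkylidene adds across the 1,1-disubstituted alkene held nearby by the O–Si–O bridge to give a ruthenacyclobutane, which cycloreverts to the trisubstituted ring alkene and a ruthenium methylidene that carries the chain and releases ethene (ring-closing olefin metathesis). The closest known reaction type is temporary-silicon-tethered ring-closing metathesis of bis-alkoxysilanes built from a 2-substituted allylic alcohol and an unsaturated alcohol, well established for seven-membered silaketals and shown, though less often, for eight-membered ones. The 1,3-dioxa-2-silacyclooct-5-ene ring is closed by forming its C5=C6 bond as an endocyclic double bond in an eight-membered ring closure, helped by the two isopropyl groups on silicon, the long Si–O bonds and high dilution. No new stereocentre is formed and the R carbinol carbon is not involved; the new stereo element is the alkene geometry, set by the ring, in which the ring CH2O and ring CH2 are expected to be cis because a trans double bond in a ring of this size is strongly strained, so the Z alkene of the target should result. The step needs chemoselectivity among five alkenes: the tetrasubstituted cyclohexene and the conjugated butenolide alkene are not expected to react with this catalyst, and the chain trisubstituted alkene could only close a cyclobutene from the methylidene side or an eleven-membered ring from the vinyl side, both expected to be slower than the eight-membered closure.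

Step 10
Reactants: 24 eight-membered cyclic diisopropylsilylene ether
Product: 25 4-[(1R,3Z,7E)-1-hydroxy-4-(hydroxymethyl)-8-methyl-10-(2,6,6-trimethylcyclohex-1-en-1-yl)deca-3,7-dien-1-yl]furan-2(5H)-one (target)
Conditions: HF·pyridine, pyridine, THF, 0 °C to rt
Reagents that add atoms: none
Why: Fluoride attacks silicon and both Si–O bonds are cleaved (desilylation driven by the strong Si–F bond) under buffered, weakly acidic conditions that should spare the butenolide, the allylic alcohol and both alkene geometries.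

## Compound list

1 | 4-(2,6,6-trimethylcyclohex-1-en-1-yl)butan-2-one (dihydro-β-ionone) | CC1=C(CCC(C)=O)C(C)(C)CCC1 | starting material
2 | 4-(2,6,6-trimethylcyclohex-1-en-1-yl)but-1-en-2-yl diethyl phosphate | CC1=C(CCC(=C)OP(=O)(OCC)OCC)C(C)(C)CCC1 | intermediate
3 | lithium 4-(2,6,6-trimethylcyclohex-1-en-1-yl)but-1-yn-1-ide | CC1=C(CCC#C[Li])C(C)(C)CCC1 | intermediate
4 | 2-(but-3-yn-1-yl)-1,3,3-trimethylcyclohex-1-ene | CC1=C(CCC#C)C(C)(C)CCC1 | intermediate
5 | dimethyl[(1E)-2-methyl-4-(2,6,6-trimethylcyclohex-1-en-1-yl)but-1-en-1-yl]alane | CC1=C(CC/C(C)=C/[Al](C)C)C(C)(C)CCC1 | intermediate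
6 | lithium butyl(dimethyl)[(1E)-2-methyl-4-(2,6,6-trimethylcyclohex-1-en-1-yl)but-1-en-1-yl]aluminate | [Li+].CC1=C(CC/C(C)=C/[Al-](C)(C)CCCC)C(C)(C)CCC1 | intermediate
7 | (3E)-4-methyl-6-(2,6,6-trimethylcyclohex-1-en-1-yl)hex-3-en-1-ol | CC1=C(CC/C(C)=C/CCO)C(C)(C)CCC1 | intermediate
8 | 2-[(3E)-6-bromo-3-methylhex-3-en-1-yl]-1,3,3-trimethylcyclohex-1-ene | CC1=C(CC/C(C)=C/CCBr)C(C)(C)CCC1 | intermediate
9 | prop-2-yn-1-ol (propargyl alcohol) | C#CCO | starting material
10 | [(3E)-4-methyl-6-(2,6,6-trimethylcyclohex-1-en-1-yl)hex-3-en-1-yl]magnesium bromide | CC1=C(CC/C(C)=C/CC[Mg]Br)C(C)(C)CCC1 | intermediate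
11 | bromomagnesium prop-2-yn-1-olate | C#CCO[Mg]Br | intermediate
12 | bromo[(1Z,5E)-2-[(bromomagnesiooxy)methyl]-6-methyl-8-(2,6,6-trimethylcyclohex-1-en-1-yl)octa-1,5-dien-1-yl]magnesium | CC1=C(CC/C(C)=C/CC/C(CO[Mg]Br)=C/[Mg]Br)C(C)(C)CCC1 | intermediate
13 | (5E)-6-methyl-2-methylidene-8-(2,6,6-trimethylcyclohex-1-en-1-yl)oct-5-en-1-ol (fragment A) | CC1=C(CC/C(C)=C/CCC(=C)CO)C(C)(C)CCC1 | intermediate
14 | furan-3-carbaldehyde | O=Cc1ccoc1 | starting material
15 | (1R)-1-(furan-3-yl)but-3-en-1-yl diisopinocampheylborinate | C=CC[C@@H](OB([C@H]1C[C@H]2C[C@H](C2(C)C)[C@@H]1C)[C@H]1C[C@H]2C[C@H](C2(C)C)[C@@H]1C)c1ccoc1 | intermediate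
16 | (1R)-1-(furan-3-yl)but-3-en-1-ol | O[C@H](CC=C)c1ccoc1 | intermediate
17 | (1R)-1-(2,3,7-trioxabicyclo[2.2.1]hept-5-en-5-yl)but-3-en-1-ol (both bridgehead diastereomers) | O[C@H](CC=C)C1=CC2OOC1O2 | intermediate
18 | 5-hydroxy-4-[(1R)-1-hydroxybut-3-en-1-yl]furan-2(5H)-one (both C5 epimers) | O[C@H](CC=C)C1=CC(=O)OC1O | intermediate
19 | sodium (2E,4R)-4-hydroxy-3-(hydroxymethyl)hepta-2,6-dienoate | [Na+].[O-]C(=O)/C=C(\CO)[C@H](O)CC=C | intermediate
20 | 4-[(1R)-1-hydroxybut-3-en-1-yl]furan-2(5H)-one (fragment B) | O[C@H](CC=C)C1=CC(=O)OC1 | intermediate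
21 | dichlorodi(propan-2-yl)silane | CC(C)[Si](Cl)(Cl)C(C)C | starting material
22 | 4-[(1R)-1-{[chlorodi(propan-2-yl)silyl]oxy}but-3-en-1-yl]furan-2(5H)-one | C=CC[C@@H](O[Si](Cl)(C(C)C)C(C)C)C1=CC(=O)OC1 | intermediate
23 | 4-[(1R)-1-({[(5E)-6-methyl-2-methylidene-8-(2,6,6-trimethylcyclohex-1-en-1-yl)oct-5-en-1-yl]oxy}di(propan-2-yl)silyl)oxybut-3-en-1-yl]furan-2(5H)-one | CC1=C(CC/C(C)=C/CCC(=C)CO[Si](C(C)C)(C(C)C)O[C@H](CC=C)C2=CC(=O)OC2)C(C)(C)CCC1 | intermediate
24 | 4-[(5Z,8R)-5-[(3E)-4-methyl-6-(2,6,6-trimethylcyclohex-1-en-1-yl)hex-3-en-1-yl]-2,2-di(propan-2-yl)-1,3-dioxa-2-silacyclooct-5-en-8-yl]furan-2(5H)-one | CC1=C(CC/C(C)=C/CC/C2=C/C[C@H](C3=CC(=O)OC3)O[Si](C(C)C)(C(C)C)OC2)C(C)(C)CCC1 | intermediate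
25 | 4-[(1R,3Z,7E)-1-hydroxy-4-(hydroxymethyl)-8-methyl-10-(2,6,6-trimethylcyclohex-1-en-1-yl)deca-3,7-dien-1-yl]furan-2(5H)-one | CC1=C(CC/C(C)=C/CC/C(=C/C[C@@H](O)C2=CC(=O)OC2)CO)C(C)(C)CCC1 | target

## Step count and risks

Total steps: 10. Longest linear sequence: 7 steps (steps 1, 2, 3, 4, 8, 9, 10); fragment B is made in steps 5 to 7 and joins at step 8.

**Step 9 (ring-closing metathesis).**
- What may go wrong: slow closure of the medium ring lets intermolecular metathesis at the vinyl group build oligomers; the vinyl-derived carbene may attack the chain trisubstituted alkene and cut off the terpenoid tail; the long Si–O bonds may relieve enough strain for some of the ring E alkene to form.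
- Fallback: an ester tether replaces the silicon tether and the furan is kept as a masked butenolide. It sets out from 13 and 16 and comes back at 25.
- Alcohol 13 would be oxidised with MnO2 in CH2Cl2 to (5E)-6-methyl-2-methylidene-8-(2,6,6-trimethylcyclohex-1-en-1-yl)oct-5-enal F1, and on with NaClO2, NaH2PO4 and 2-methylbut-2-ene (Pinnick oxidation) to (5E)-6-methyl-2-methylidene-8-(2,6,6-trimethylcyclohex-1-en-1-yl)oct-5-enoic acid F2.
- Steglich esterification (DCC, DMAP) with 16 should give (1R)-1-(furan-3-yl)but-3-en-1-yl (5E)-6-methyl-2-methylidene-8-(2,6,6-trimethylcyclohex-1-en-1-yl)oct-5-enoate F3.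
- Ring-closing metathesis with the second-generation Grubbs catalyst RuCl2(PCy3)(H2IMes)(=CHPh) should then close a six-membered unsaturated lactone, (6R)-6-(furan-3-yl)-3-[(3E)-4-methyl-6-(2,6,6-trimethylcyclohex-1-en-1-yl)hex-3-en-1-yl]-5,6-dihydro-2H-pyran-2-one F4. This is a well-tested ring size in which the alkene can only be cis.
- Excess iBu2AlH in CH2Cl2 (−78 to 0 °C) should reduce the lactone to (1R,3Z,7E)-1-(furan-3-yl)-4-(hydroxymethyl)-8-methyl-10-(2,6,6-trimethylcyclohex-1-en-1-yl)deca-3,7-dien-1-ol F5.
- Singlet oxygen with iPr2NEt at −78 °C (conditions of step 6; the furan is the most reactive partner) should give 5-hydroxy-4-[(1R,3Z,7E)-1-hydroxy-4-(hydroxymethyl)-8-methyl-10-(2,6,6-trimethylcyclohex-1-en-1-yl)deca-3,7-dien-1-yl]furan-2(5H)-one F6. NaBH4 and then acid (conditions of step 7) would convert it into 25.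

**Step 4 (carbomagnesiation).**
- What may go wrong: the acetylenic C–H of 11 may protonate Grignard reagent 10 faster than copper-catalysed addition occurs, and Wurtz coupling may consume 8 while the Grignard reagent forms.
- Fallback: an sp3–sp2 cross-coupling replaces the carbometalation. It sets out from 8 (through 10) and comes back at 13.
- Commercial 2-bromoprop-2-en-1-ol would be silylated (tert-butyldimethylsilyl chloride, imidazole) to [(2-bromoprop-2-en-1-yl)oxy](tert-butyl)dimethylsilane F7.
- Grignard reagent 10 would be transmetalated with ZnCl2 in THF to [(3E)-4-methyl-6-(2,6,6-trimethylcyclohex-1-en-1-yl)hex-3-en-1-yl]zinc chloride F8.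
- Negishi coupling of F8 with F7 under PdCl2(dppf) should give tert-butyl(dimethyl){[(5E)-6-methyl-2-methylidene-8-(2,6,6-trimethylcyclohex-1-en-1-yl)oct-5-en-1-yl]oxy}silane F9, and Bu4NF in THF would release 13.

**Step 8 (mixed silaketal).**
- What may go wrong: exchange at silicon may give the two symmetrical bis-ethers; the first silylation of the hindered carbinol may stall; chlorosilane 22 may hydrolyse before 13 is added.
- Fallback: a monofunctional silicon reagent with later activation of Si–H replaces the dichlorosilane. It sets out from 20 and comes back at 23.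
- Alcohol 20 would be treated with chlorodi(propan-2-yl)silane and imidazole to give 4-[(1R)-1-{[di(propan-2-yl)silyl]oxy}but-3-en-1-yl]furan-2(5H)-one F10, which cannot react a second time.
- N-Bromosuccinimide in CH2Cl2 at 0 °C should convert the Si–H bond into Si–Br, giving 4-[(1R)-1-{[bromodi(propan-2-yl)silyl]oxy}but-3-en-1-yl]furan-2(5H)-one F11.
- Addition of 13 and imidazole should then give 23.

## Further compounds

F1 | step 9 | (5E)-6-methyl-2-methylidene-8-(2,6,6-trimethylcyclohex-1-en-1-yl)oct-5-enal | CC1=C(CC/C(C)=C/CCC(=C)C=O)C(C)(C)CCC1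
F2 | step 9 | (5E)-6-methyl-2-methylidene-8-(2,6,6-trimethylcyclohex-1-en-1-yl)oct-5-enoic acid | CC1=C(CC/C(C)=C/CCC(=C)C(=O)O)C(C)(C)CCC1
F3 | step 9 | (1R)-1-(furan-3-yl)but-3-en-1-yl (5E)-6-methyl-2-methylidene-8-(2,6,6-trimethylcyclohex-1-en-1-yl)oct-5-enoate | CC1=C(CC/C(C)=C/CCC(=C)C(=O)O[C@H](CC=C)c2ccoc2)C(C)(C)CCC1
F4 | step 9 | (6R)-6-(furan-3-yl)-3-[(3E)-4-methyl-6-(2,6,6-trimethylcyclohex-1-en-1-yl)hex-3-en-1-yl]-5,6-dihydro-2H-pyran-2-one | CC1=C(CC/C(C)=C/CCC2=CC[C@H](c3ccoc3)OC2=O)C(C)(C)CCC1
F5 | step 9 | (1R,3Z,7E)-1-(furan-3-yl)-4-(hydroxymethyl)-8-methyl-10-(2,6,6-trimethylcyclohex-1-en-1-yl)deca-3,7-dien-1-ol | CC1=C(CC/C(C)=C/CC/C(=C/C[C@@H](O)c2ccoc2)CO)C(C)(C)CCC1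
F6 | step 9 | 5-hydroxy-4-[(1R,3Z,7E)-1-hydroxy-4-(hydroxymethyl)-8-methyl-10-(2,6,6-trimethylcyclohex-1-en-1-yl)deca-3,7-dien-1-yl]furan-2(5H)-one | CC1=C(CC/C(C)=C/CC/C(=C/C[C@@H](O)C2=CC(=O)OC2O)CO)C(C)(C)CCC1
F7 | step 4 | [(2-bromoprop-2-en-1-yl)oxy](tert-butyl)dimethylsilane | C=C(Br)CO[Si](C)(C)C(C)(C)C
F8 | step 4 | [(3E)-4-methyl-6-(2,6,6-trimethylcyclohex-1-en-1-yl)hex-3-en-1-yl]zinc chloride | CC1=C(CC/C(C)=C/CC[Zn]Cl)C(C)(C)CCC1
F9 | step 4 | tert-butyl(dimethyl){[(5E)-6-methyl-2-methylidene-8-(2,6,6-trimethylcyclohex-1-en-1-yl)oct-5-en-1-yl]oxy}silane | CC1=C(CC/C(C)=C/CCC(=C)CO[Si](C)(C)C(C)(C)C)C(C)(C)CCC1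
F10 | step 8 | 4-[(1R)-1-{[di(propan-2-yl)silyl]oxy}but-3-en-1-yl]furan-2(5H)-one | C=CC[C@@H](O[SiH](C(C)C)C(C)C)C1=CC(=O)OC1
F11 | step 8 | 4-[(1R)-1-{[bromodi(propan-2-yl)silyl]oxy}but-3-en-1-yl]furan-2(5H)-one | C=CC[C@@H](O[Si](Br)(C(C)C)C(C)C)C1=CC(=O)OC1
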